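**Retrosynthetic overview**

- The last two steps only unmask: the target comes from its penta-O-benzyl ether in which the lower cis-3,4-diol is tied as a cyclic carbonate.
- Key disconnection: one retrosynthetic move opens the upper pyran ring (upper ring C) at C2–C3 and cuts the interflavan C4–C6 bond. This leads to a racemic 2-aryl-7-vinyl-1,3-benzodioxole and a protected teracacidin unit (acetal opening, Prins closure, Friedel–Crafts capture in one flask).
- Enabling feature: in the upper ring A the pyran oxygen O1 (on C8a) and the 8-OH (on C8) sit on adjacent carbons, so they can be tied through C2 as a benzodioxole that already holds the O1–C2 bond and releases 8-OH on ionization. C4 is para to the 7-oxygen (cation stabilization), and C6 of the lower ring A is ortho to O7 and para to O1 (nucleophile).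
- Lower unit: its ring C comes preformed from daphnetin, C2 is set by enantioselective arylation of the chromene acetal, and the all-cis C3/C4 oxygens come from anti bromohydrin formation followed by invertive carboxylative closure.
- Ring order: lower ring C (from the coumarin), then the temporary carbonate ring, then the temporary benzodioxole ring, and last the upper ring C in the key step.

Key step: step 10

Remark on stereochemistry: the upper unit is 2,4-trans (2S,4S in the target) and the lower unit is all-cis (2R,3R,4R). Several CIP descriptors change along the route (benzyl ethers, bromide, carbonate) although no configuration changes after it is set. For the two catalyst-controlled steps (3 and 10) the antipode of ligand or acid that delivers the stated configuration is assumed to be fixed in a first screen; the antipode written in step 10 stands for that choice of acid.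

**Route**

Step 1
Reactants: 1 daphnetin (7,8-dihydroxy-2H-chromen-2-one)
Product: 2 7,8-bis(benzyloxy)-2H-chromen-2-one
Conditions: BnBr, K2CO3, DMF, 60 °C
Reagents that add atoms: benzyl bromide, BrCc1ccccc1
Why: Williamson O-benzylation of both phenols under carbonate base should leave the lactone untouched.

Step 2
Reactants: 2 7,8-bis(benzyloxy)-2H-chromen-2-one
Product: 4 7,8-bis(benzyloxy)-2-ethoxy-2H-chromene (racemic), via 2H-chromen-2-ol lactol 3 (not isolated)
Conditions: i-Bu2AlH, CH2Cl2, −78 °C; aq. potassium sodium tartrate; then EtOH, PPTS (cat.), 4 Å MS, 25 °C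
Reagents that add atoms: ethanol, CCO
Why: Partial lactone reduction at −78 °C should stop at the lactol, and acid-catalysed acetalization in ethanol through the 2H-chromenylium ion should give the mixed acetal.

Step 3
Reactants: 4 7,8-bis(benzyloxy)-2-ethoxy-2H-chromene; 5 [4-(benzyloxy)phenyl]boronic acid
Product: 6 (2S)-7,8-bis(benzyloxy)-2-[4-(benzyloxy)phenyl]-2H-chromene
Conditions: Ni(cod)2 (5 mol%), TADDOL-derived P-phenylphosphonite (2,2-dimethyl-4,4,6,8,8-pentaphenyl-tetrahydro-1,3-dioxolo[4,5-e][1,3,2]dioxaphosphepine, 10 mol%; enantiomer chosen for the required 2S configuration of 6), 1,4-dioxane/t-AmOH, 25 °C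
Reagents that add atoms: none
Why: Enantioselective nickel-catalysed arylation of a 2-alkoxy-2H-chromene with an arylboronic acid is a known reaction class (boronic-acid-assisted ionization to the benzopyrylium ion, capture by zerovalent nickel, transmetalation, reductive elimination at C2), and the chiral phosphonite sets C2.

Step 4
Reactants: 6 (2S)-7,8-bis(benzyloxy)-2-[4-(benzyloxy)phenyl]-2H-chromene
Product: 7 (2R,3S,4R)-7,8-bis(benzyloxy)-2-[4-(benzyloxy)phenyl]-3-bromo-3,4-dihydro-2H-chromen-4-ol
Conditions: NBS, NaHCO3, acetone/H2O, 0 °C, dark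
Reagents that add atoms: N-bromosuccinimide, O=C1CCC(=O)N1Br; water, O
Why: In this halohydrin reaction the bromonium ion should form on the face of C3=C4 anti to the 2-aryl group and water should open it at the benzylic, 7-alkoxy-stabilized C4 from the opposite face, so C3 (Br trans to aryl) and C4 (OH cis to aryl) are set by the C2 centre.

Step 5
Reactants: 7 (2R,3S,4R)-7,8-bis(benzyloxy)-2-[4-(benzyloxy)phenyl]-3-bromo-3,4-dihydro-2H-chromen-4-ol
Product: 9 (2R,3S,4R)-7,8-bis(benzyloxy)-2-[4-(benzyloxy)phenyl]-3,4-dihydro-2H-chromene-3,4-diyl carbonate, via cesium 4-yl carbonate 8 (not isolated)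
Conditions: Cs2CO3, CO2 (1 atm), DMF, 25 → 45 °C
Reagents that add atoms: carbon dioxide, O=C=O
Why: In this carboxylative cyclization of a vicinal halohydrin the C4 alkoxide should take up CO2 and the carbonate oxygen should displace the anti C3 bromide (5-exo-tet SN2), so C3 is inverted and both oxygens end cis to each other and to the 2-aryl group (all-cis).

Step 6
Reactants: 10 2,3,4-trihydroxybenzaldehyde
Product: 11 4-(benzyloxy)-2,3-dihydroxybenzaldehyde
Conditions: BnBr (1.0 equiv), NaHCO3, NaI (cat.), DMF, 40 °C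
Reagents that add atoms: benzyl bromide, BrCc1ccccc1
Why: Regioselective Williamson etherification should occur because hydrogen carbonate ionizes only the most acidic 4-OH (para to the formyl group), while the 2-OH is held in a hydrogen bond to the aldehyde.

Step 7
Reactants: 12 4-(benzyloxy)benzaldehyde
Product: 13 1-(benzyloxy)-4-(dimethoxymethyl)benzene
Conditions: HC(OMe)3, p-TsOH·H2O (cat.), 25 °C; Et3N quench
Reagents that add atoms: trimethyl orthoformate, COC(OC)OC
Why: Acid-catalysed acetalization with the orthoester as methoxy donor should convert the aldehyde into its dimethyl acetal.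

Step 8
Reactants: 11 4-(benzyloxy)-2,3-dihydroxybenzaldehyde; 13 1-(benzyloxy)-4-(dimethoxymethyl)benzene
Product: 14 7-(benzyloxy)-2-[4-(benzyloxy)phenyl]-1,3-benzodioxole-4-carbaldehyde (racemic)
Conditions: PPTS (cat.), toluene, 100 °C, 5 Å MS (removal of MeOH)
Reagents that add atoms: none
Why: Acid-catalysed transacetalization onto the catechol with removal of methanol should give the 2-aryl-1,3-benzodioxole, since the chelated, electron-rich formyl group is the poorest acetal acceptor present; the new acetal centre forms as a racemate, which is of no consequence.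

Step 9
Reactants: 14 7-(benzyloxy)-2-[4-(benzyloxy)phenyl]-1,3-benzodioxole-4-carbaldehyde
Product: 15 4-(benzyloxy)-2-[4-(benzyloxy)phenyl]-7-ethenyl-1,3-benzodioxole (racemic)
Conditions: Ph3PCH3Br, KOt-Bu, THF, 0 → 25 °C
Reagents that add atoms: methyltriphenylphosphonium bromide, C[P+](c1ccccc1)(c1ccccc1)c1ccccc1.[Br-]
Why: Wittig methylenation should convert the aldehyde into the styrene, and the acetal is stable to the basic ylide.

Step 10
Reactants: 15 4-(benzyloxy)-2-[4-(benzyloxy)phenyl]-7-ethenyl-1,3-benzodioxole; 9 (2R,3S,4R)-7,8-bis(benzyloxy)-2-[4-(benzyloxy)phenyl]-3,4-dihydro-2H-chromene-3,4-diyl carbonate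
Product: 18 (2R,3S,4R)-7,8-bis(benzyloxy)-6-{(2S,4R)-7-(benzyloxy)-2-[4-(benzyloxy)phenyl]-8-hydroxychroman-4-yl}-2-[4-(benzyloxy)phenyl]chromane-3,4-diyl carbonate, via ring-opened aryloxycarbenium ion 16 (not isolated), via flavan-4-yl cation 17 (not isolated)
Conditions: 9 (2 equiv, excess recovered), (R)-3,3'-bis(2,4,6-triisopropylphenyl)-1,1'-binaphthalene-2,2'-diyl N-triflylphosphoramide (10 mol%), 5 Å MS, CH2Cl2, −60 → −20 °C, slow addition of 15
Reagents that add atoms: none
Why: Proposed new method: the chiral acid opens the acid-labile 2-aryl-1,3-benzodioxole of 15 at the acetal C–O bond on the benzyloxy side, which gives aryloxycarbenium ion 16 on the oxygen next to the vinyl group and frees the 8-OH as a hydrogen-bond anchor for the chiral phosphoramide anion; the vinyl CH2 then attacks the carbenium carbon (Prins closure, forming the C2–C3 bond and the upper pyran ring) to give 4-yl cation 17, which C6 of 9 captures in a Friedel–Crafts step with return of the proton to the catalyst. The one ring closed is six-membered and is closed in the endo mode with respect to both the C=O+ and the C=C bond, the only mode that places the positive charge at the benzylic C4, where it is stabilized by O1 (ortho) and the 7-benzyloxy group (para). The closest known reaction types are Prins/Friedel–Crafts cyclizations of homoallylic alcohols with aldehydes and arenes, chiral phosphoramide- and imidodiphosphorimidate-catalysed Prins and oxa-Pictet–Spengler closures through oxocarbenium ion pairs, and acid-mediated arylation of flavan-4-yl cations in proanthocyanidin synthesis, whereas the opening of a catechol acetal as the entry is new. C2 (S) is set by the catalyst in the C–C bond-forming step, the racemic acetal centre of 15 being erased on ionization (stereoconvergent), and C4 is set by the substrate, since the arene should add pseudo-axially to the half-chair cation anti to the equatorial 2-aryl group (2,4-trans). The step needs chemoselective ionization of the acetal over protonation of the styrene and over loss of the cyclic carbonate of 9 (secured by the far greater lability of the electron-rich aryl acetal and by the acyl-deactivated, ring-tethered C4–O bond of 9), a productive opening (opening toward the other oxygen cannot cyclize, since it would need a meta-bridged ring, and only recloses) and attack at C6 of 9 (ortho to the 7-benzyloxy group and para to the pyran oxygen, whereas C5 is peri-hindered). Slow addition of 15 to excess 9 should keep cation 17 from adding to a second molecule of 15, and any flav-3-ene formed by proton loss from 17 can re-enter by reprotonation.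

Step 11
Reactants: 18 the dimer cyclic carbonate
Product: 19 (2R,3R,4R)-7,8-bis(benzyloxy)-6-{(2S,4R)-7-(benzyloxy)-2-[4-(benzyloxy)phenyl]-8-hydroxychroman-4-yl}-2-[4-(benzyloxy)phenyl]chromane-3,4-diol
Conditions: K2CO3 (cat.), MeOH/THF, 0 → 25 °C; aq. NH4Cl
Reagents that add atoms: none
Why: Base-catalysed methanolysis (transesterification) of the cyclic carbonate should free the cis-3,4-diol without touching any stereocentre, and with the lower 7-oxygen still benzylated no para-quinone methide can form from C4.

Step 12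
Reactants: 19 the penta-O-benzyl dimer diol
Product: 20 (2R,3R,4R)-6-[(2S,4S)-7,8-dihydroxy-2-(4-hydroxyphenyl)chroman-4-yl]-2-(4-hydroxyphenyl)chromane-3,4,7,8-tetrol (target)
Conditions: H2 (1 atm), Pd(OH)2/C, EtOAc/MeOH, 25 °C; filtration under argon
Reagents that add atoms: none
Why: Neutral hydrogenolysis should cleave the five benzyl aryl ethers, whereas the secondary benzylic 4-OH and the two benzylic C2–O1 ring bonds are cleaved far more slowly, so no stereocentre is touched.

**Compound list**

1 | daphnetin (7,8-dihydroxy-2H-chromen-2-one) | O=C1C=Cc2ccc(O)c(O)c2O1 | starting material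
2 | 7,8-bis(benzyloxy)-2H-chromen-2-one | O=C1C=Cc2ccc(OCc3ccccc3)c(OCc3ccccc3)c2O1 | intermediate
3 | 7,8-bis(benzyloxy)-2H-chromen-2-ol (racemic lactol) | OC1C=Cc2ccc(OCc3ccccc3)c(OCc3ccccc3)c2O1 | intermediate (not isolated)
4 | 7,8-bis(benzyloxy)-2-ethoxy-2H-chromene (racemic) | CCOC1C=Cc2ccc(OCc3ccccc3)c(OCc3ccccc3)c2O1 | intermediate
5 | [4-(benzyloxy)phenyl]boronic acid | OB(O)c1ccc(OCc2ccccc2)cc1 | starting material
6 | (2S)-7,8-bis(benzyloxy)-2-[4-(benzyloxy)phenyl]-2H-chromene | C(c1ccccc1)Oc1ccc([C@@H]2C=Cc3ccc(OCc4ccccc4)c(OCc4ccccc4)c3O2)cc1 | intermediate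
7 | (2R,3S,4R)-7,8-bis(benzyloxy)-2-[4-(benzyloxy)phenyl]-3-bromo-3,4-dihydro-2H-chromen-4-ol (Br trans to 2-aryl, OH cis to 2-aryl) | c1cc2c(c(OCc3ccccc3)c1OCc1ccccc1)O[C@H](c1ccc(OCc3ccccc3)cc1)[C@@H](Br)[C@@H]2O | intermediate
8 | cesium (2R,3R,4R)-7,8-bis(benzyloxy)-2-[4-(benzyloxy)phenyl]-3-bromo-3,4-dihydro-2H-chromen-4-yl carbonate | c1cc2c(c(OCc3ccccc3)c1OCc1ccccc1)O[C@H](c1ccc(OCc3ccccc3)cc1)[C@@H](Br)[C@@H]2OC(=O)[O-].[Cs+] | intermediate (not isolated)
9 | (2R,3S,4R)-7,8-bis(benzyloxy)-2-[4-(benzyloxy)phenyl]-3,4-dihydro-2H-chromene-3,4-diyl carbonate (all-cis; tri-O-benzylteracacidin 3,4-carbonate) | c1cc2c(c(OCc3ccccc3)c1OCc1ccccc1)O[C@H](c1ccc(OCc3ccccc3)cc1)[C@@H]1OC(=O)O[C@H]21 | intermediate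
10 | 2,3,4-trihydroxybenzaldehyde | O=Cc1ccc(O)c(O)c1O | starting material
11 | 4-(benzyloxy)-2,3-dihydroxybenzaldehyde | O=Cc1ccc(OCc2ccccc2)c(O)c1O | intermediate
12 | 4-(benzyloxy)benzaldehyde | O=Cc1ccc(OCc2ccccc2)cc1 | starting material
13 | 1-(benzyloxy)-4-(dimethoxymethyl)benzene | COC(OC)c1ccc(OCc2ccccc2)cc1 | intermediate
14 | 7-(benzyloxy)-2-[4-(benzyloxy)phenyl]-1,3-benzodioxole-4-carbaldehyde (racemic at the acetal carbon) | O=Cc1ccc(OCc2ccccc2)c2OC(c3ccc(OCc4ccccc4)cc3)Oc12 | intermediate
15 | 4-(benzyloxy)-2-[4-(benzyloxy)phenyl]-7-ethenyl-1,3-benzodioxole (racemic at the acetal carbon) | C=Cc1ccc(OCc2ccccc2)c2OC(c3ccc(OCc4ccccc4)cc3)Oc12 | intermediate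
16 | [3-(benzyloxy)-6-ethenyl-2-hydroxyphenoxy][4-(benzyloxy)phenyl]methylium (ring-opened aryloxycarbenium ion) | C=Cc1ccc(OCc2ccccc2)c(O)c1[O+]=Cc1ccc(OCc2ccccc2)cc1 | intermediate (not isolated)
17 | (2S)-7-(benzyloxy)-2-[4-(benzyloxy)phenyl]-8-hydroxy-3,4-dihydro-2H-chromen-4-ylium | C(c1ccccc1)Oc1ccc([C@@H]2C[CH+]c3ccc(OCc4ccccc4)c(O)c3O2)cc1 | intermediate (not isolated)
18 | (2R,3S,4R)-7,8-bis(benzyloxy)-6-{(2S,4R)-7-(benzyloxy)-2-[4-(benzyloxy)phenyl]-8-hydroxychroman-4-yl}-2-[4-(benzyloxy)phenyl]chromane-3,4-diyl carbonate (upper unit 2,4-trans, lower unit all-cis) | C(c1ccccc1)Oc1ccc([C@@H]2C[C@@H](c3cc4c(c(OCc5ccccc5)c3OCc3ccccc3)O[C@H](c3ccc(OCc5ccccc5)cc3)[C@@H]3OC(=O)O[C@H]43)c3ccc(OCc4ccccc4)c(O)c3O2)cc1 | intermediate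
19 | (2R,3R,4R)-7,8-bis(benzyloxy)-6-{(2S,4R)-7-(benzyloxy)-2-[4-(benzyloxy)phenyl]-8-hydroxychroman-4-yl}-2-[4-(benzyloxy)phenyl]chromane-3,4-diol | C(c1ccccc1)Oc1ccc([C@@H]2C[C@@H](c3cc4c(c(OCc5ccccc5)c3OCc3ccccc3)O[C@H](c3ccc(OCc5ccccc5)cc3)[C@H](O)[C@@H]4O)c3ccc(OCc4ccccc4)c(O)c3O2)cc1 | intermediate
20 | (2R,3R,4R)-6-[(2S,4S)-7,8-dihydroxy-2-(4-hydroxyphenyl)chroman-4-yl]-2-(4-hydroxyphenyl)chromane-3,4,7,8-tetrol | Oc1ccc([C@@H]2C[C@@H](c3cc4c(c(O)c3O)O[C@H](c3ccc(O)cc3)[C@H](O)[C@@H]4O)c3ccc(O)c(O)c3O2)cc1 | target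

**Totals and risks**

Total step count: 12. Longest linear sequence: 8 steps (steps 1–5, then 10–12, from daphnetin).

Steps most likely to fail:

Step 10 (proposed new method). The ion pair of 16 may be too loose for useful facial control in the ring closure, and cation 17 may be lost to proton loss or to addition to a second molecule of 15 before 9 intercepts it. The fallback uses known chemistry and takes the upper ring C preformed; it sets out from flavene 6 and carbonate 9. Protonation of the electron-rich C3=C4 bond of 6 with a catalytic strong acid (CF3SO3H or BF3·OEt2, CH2Cl2, −40 °C) in the presence of excess 9 should give the corresponding flavan-4-yl cation (acid-catalysed hydroarylation of a styrene-type alkene). Capture by C6 of 9 anti to the 2-aryl group should give (2R,3S,4R)-7,8-bis(benzyloxy)-6-{(2S,4R)-7,8-bis(benzyloxy)-2-[4-(benzyloxy)phenyl]chroman-4-yl}-2-[4-(benzyloxy)phenyl]chromane-3,4-diyl carbonate F1. Methanolysis (K2CO3, MeOH/THF) should then give the hexa-O-benzyl dimer diol F2, and hydrogenolysis over Pd(OH)2/C returns to the route at target 20.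

Step 5. The displacement at C3, a secondary carbon flanked by two oxygenated carbons, may be slow, so that epoxide formation and solvolysis at the benzylic C4 take over and the C4 configuration is lost. The fallback sets out from bromohydrin 7. Acylation of the 4-OH (Boc2O, DMAP, MeCN) should give tert-butyl (2R,3R,4R)-7,8-bis(benzyloxy)-2-[4-(benzyloxy)phenyl]-3-bromo-3,4-dihydro-2H-chromen-4-yl carbonate F3. Silver-assisted departure of bromide (AgOSO2CF3, 2,6-di-tert-butylpyridine, CH2Cl2), with anchimeric attack of the Boc carbonyl oxygen from the opposite face and loss of 2-methylpropene, returns to the route at carbonate 9.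

Step 3. Enantiomeric purity may be eroded by reversible ionization of the very electron-rich acetal or by a poorly matched ligand, and oxidative addition may be sluggish. The fallback sets out from 11 and 12. 3-O-Benzylation of 11 (BnBr, K2CO3, DMF; the chelated 2-OH stays free) should give 3,4-bis(benzyloxy)-2-hydroxybenzaldehyde F4. Wittig homologation of 12 with (triphenylphosphoranylidene)acetaldehyde (toluene, 80 °C) should give (E)-3-[4-(benzyloxy)phenyl]prop-2-enal F5. An iminium/enamine-catalysed domino oxa-Michael/aldol condensation of F4 with F5 (α,α-diphenylprolinol trimethylsilyl ether, benzoic acid, toluene) should give (2R)-7,8-bis(benzyloxy)-2-[4-(benzyloxy)phenyl]-2H-chromene-3-carbaldehyde F6. Tsuji–Wilkinson decarbonylation with RhCl(PPh3)3 returns to the route at flavene 6.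

**Further compounds**

F1 | step 10 | (2R,3S,4R)-7,8-bis(benzyloxy)-6-{(2S,4R)-7,8-bis(benzyloxy)-2-[4-(benzyloxy)phenyl]chroman-4-yl}-2-[4-(benzyloxy)phenyl]chromane-3,4-diyl carbonate | C(c1ccccc1)Oc1ccc([C@@H]2C[C@@H](c3cc4c(c(OCc5ccccc5)c3OCc3ccccc3)O[C@H](c3ccc(OCc5ccccc5)cc3)[C@@H]3OC(=O)O[C@H]43)c3ccc(OCc4ccccc4)c(OCc4ccccc4)c3O2)cc1
F2 | step 10 | (2R,3R,4R)-7,8-bis(benzyloxy)-6-{(2S,4R)-7,8-bis(benzyloxy)-2-[4-(benzyloxy)phenyl]chroman-4-yl}-2-[4-(benzyloxy)phenyl]chromane-3,4-diol | C(c1ccccc1)Oc1ccc([C@@H]2C[C@@H](c3cc4c(c(OCc5ccccc5)c3OCc3ccccc3)O[C@H](c3ccc(OCc5ccccc5)cc3)[C@H](O)[C@@H]4O)c3ccc(OCc4ccccc4)c(OCc4ccccc4)c3O2)cc1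
F3 | step 5 | tert-butyl (2R,3R,4R)-7,8-bis(benzyloxy)-2-[4-(benzyloxy)phenyl]-3-bromo-3,4-dihydro-2H-chromen-4-yl carbonate | c1cc2c(c(OCc3ccccc3)c1OCc1ccccc1)O[C@H](c1ccc(OCc3ccccc3)cc1)[C@@H](Br)[C@@H]2OC(=O)OC(C)(C)C
F4 | step 3 | 3,4-bis(benzyloxy)-2-hydroxybenzaldehyde | O=Cc1ccc(OCc2ccccc2)c(OCc2ccccc2)c1O
F5 | step 3 | (E)-3-[4-(benzyloxy)phenyl]prop-2-enal | O=C/C=C/c1ccc(OCc2ccccc2)cc1
F6 | step 3 | (2R)-7,8-bis(benzyloxy)-2-[4-(benzyloxy)phenyl]-2H-chromene-3-carbaldehyde | O=CC1=Cc2ccc(OCc3ccccc3)c(OCc3ccccc3)c2O[C@@H]1c1ccc(OCc2ccccc2)cc1
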